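**Retrosynthetic overview**
- Ring C (pyranone) is closed last: the O1–C2 bond comes from a catalyst-controlled 6-endo oxa-Michael addition of an ortho-OH onto the open (E)-enone of an acylphloroglucinol (chalcone-isomerase logic), and this sets C2.
- Ring A (arene) is closed before that: the C4a–C5 bond comes from a chalcone-synthase-type Claisen cyclisation/aromatisation of a linear 3,5,7-triketo ester that already carries both C-methyl groups as propionate-type units.
- The tetraketide chain comes from 1,2-acylation of a diketo-ester trianion with the C20 (E)-enoyl Weinreb amide.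
- Building blocks: methyl 2-methyl-3-oxopentanoate plus N-methoxy-N-methylacetamide (diketo ester); octadecanal plus a Weinreb-amide phosphonate (enamide).
- Order of ring formation: ring A (step 4), then ring C (step 5).

Assumption: the biosynthesis is taken to be chalcone-synthase-like (C20 (E)-2-enoyl starter, three chain extensions to a linear tetraketide, Claisen closure to the acylphloroglucinol, then oxa-Michael closure of the pyranone); the target stereocentre is (S).

**Route**

Step 1
Reactants: 1 octadecanal; 2 diethyl [2-(methoxy(methyl)amino)-2-oxoethyl]phosphonate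
Product: 3 (2E)-N-methoxy-N-methylicos-2-enamide
Conditions: NaH, THF, 0 °C to rt
Reagents that add atoms: none
Why: Horner–Wadsworth–Emmons olefination of an aliphatic aldehyde with the stabilised amide phosphonate gives the (E)-enamide (typically >95:5 E) and installs the Weinreb group needed for a clean 1,2-acylation later.

Step 2
Reactants: 4 methyl 2-methyl-3-oxopentanoate; 5 N-methoxy-N-methylacetamide
Product: 7 methyl 2,4-dimethyl-3,5-dioxohexanoate, via dilithium dienolate Li2C7H10O3 6 (not isolated)
Conditions: LiN(iPr)2 (2.1 equiv), THF, 0 °C; then 5, −78 to 0 °C; cold 1 M HCl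
Reagents that add atoms: none
Why: Huckin–Weiler γ-acylation of a β-keto ester dianion: the second-formed C4 carbanion attacks the Weinreb amide, whose adduct releases the ketone only on work-up so acylation stops at one acetyl; the two methyl-bearing stereocentres are left uncontrolled because both become aromatic sp2 carbons in step 4.

Step 3
Reactants: 7 methyl 2,4-dimethyl-3,5-dioxohexanoate; 3 (2E)-N-methoxy-N-methylicos-2-enamide
Product: 9 methyl (8E)-2,4-dimethyl-3,5,7-trioxohexacos-8-enoate, via trilithium trienolate Li3C9H11O4 8 (not isolated)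
Conditions: LiN(iPr)2 (3.1 equiv), THF, −78 to 0 °C; then 3 (0.9 equiv), −78 to −10 °C; cold 1 M HCl to pH 3–4
Reagents that add atoms: none
Why: Harris-type polyanion acylation: C2 and C4 are fully substituted enolate carbons, so only the terminal CH2 carbanion reacts, and it attacks the Weinreb amide at C=O (1,2) rather than at the β-carbon, giving the tetraketide with the (E)-enone masked until the quench.

Step 4
Reactants: 9 methyl (8E)-2,4-dimethyl-3,5,7-trioxohexacos-8-enoate
Product: 11 (2E)-1-(2,4,6-trihydroxy-3,5-dimethylphenyl)icos-2-en-1-one, via cyclic triketone 10 (not isolated)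
Conditions: Mg(OMe)2 (6 equiv), MeOH, Ar, 0 to 40 °C; then cold 1 M HCl/EtOAc (−10 °C); crude used at once
Reagents that add atoms: none
Why: Biomimetic Claisen (Dieckmann-type) cyclisation: the C6 carbon of the Mg2+-bound 5,7-diketonate attacks the C1 ester, methoxide leaves and triple enolisation of 10 gives the arene; the aldol fold (C2 onto C7) cannot aromatise because C2 bears a methyl, lactone and pyranone side-equilibria are reversible in methoxide, and the product is expected to stay as the open polyphenoxide in strong base so the enone is freed only on cold acidification (no stereocentre formed).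

Step 5
Reactants: 11 (2E)-1-(2,4,6-trihydroxy-3,5-dimethylphenyl)icos-2-en-1-one
Product: 12 (2S)-2-heptadecyl-5,7-dihydroxy-6,8-dimethyl-2,3-dihydro-4H-chromen-4-one
Conditions: 1-[3,5-bis(trifluoromethyl)phenyl]-3-(9-deoxy-epi-quinidin-9-yl)thiourea (10 mol%), PhMe–CH2Cl2 (5:1), −30 °C, 24–48 h; acidic silica plug; recrystallisation to upgrade ee
Reagents that add atoms: none
Why: Proposed new method: enantioselective 6-endo-trig oxa-Michael closure of an unprotected 2',6'-dihydroxyaryl alkenyl ketone, in which one ortho-OH stays hydrogen-bonded to C=O and lowers the enone LUMO as a built-in Brønsted acid, the other ortho-OH (pKa about 8) is deprotonated by the quinuclidine nitrogen while the thiourea N–H pair binds the carbonyl/enolate oxygen, so the phenoxide is delivered to one enone face inside the ion pair and C2 is set as (S); the sense of induction cannot be predicted for this substrate class and must be confirmed in the first run by chiral HPLC and CD (the quinine-derived pseudo-enantiomer gives the antipode; (S) here is spatially the (2R) series of 2-arylchromanones because alkyl ranks below C3), low temperature and absence of free base keep the uncatalysed closure and retro-oxa-Michael racemisation slow, and the closest known reaction type is the cinchona-alkaloid or bifunctional-thiourea-catalysed oxa-Michael cyclisation of 2'-hydroxychalcones and 2'-hydroxyaryl alkylidene β-keto esters to flavanones and 2-alkylchromanones.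

**Compound list**

1 | octadecanal | CCCCCCCCCCCCCCCCCC=O | starting material
2 | diethyl [2-(methoxy(methyl)amino)-2-oxoethyl]phosphonate | CCOP(=O)(CC(=O)N(C)OC)OCC | starting material
3 | (2E)-N-methoxy-N-methylicos-2-enamide | CCCCCCCCCCCCCCCCC/C=C/C(=O)N(C)OC | intermediate
4 | methyl 2-methyl-3-oxopentanoate (racemic) | CCC(=O)C(C)C(=O)OC | starting material
5 | N-methoxy-N-methylacetamide | CC(=O)N(C)OC | starting material
6 | dilithium 1-methoxy-2-methylpenta-1,3-diene-1,3-bis(olate), the dienolate of 4 (not isolated) | [Li+].[Li+].COC([O-])=C(C)C([O-])=CC | intermediate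
7 | methyl 2,4-dimethyl-3,5-dioxohexanoate (mixture of diastereomers and enol tautomers) | CC(=O)C(C)C(=O)C(C)C(=O)OC | intermediate
8 | trilithium 1-methoxy-2,4-dimethylhexa-1,3,5-triene-1,3,5-tris(olate), the trienolate of 7 (not isolated) | [Li+].[Li+].[Li+].COC([O-])=C(C)C([O-])=C(C)C([O-])=C | intermediate
9 | methyl (8E)-2,4-dimethyl-3,5,7-trioxohexacos-8-enoate (mixture of diastereomers and enol tautomers) | CCCCCCCCCCCCCCCCC/C=C/C(=O)CC(=O)C(C)C(=O)C(C)C(=O)OC | intermediate
10 | 2-[(2E)-icos-2-enoyl]-4,6-dimethylcyclohexane-1,3,5-trione (not isolated, stereocentres undefined) | CCCCCCCCCCCCCCCCC/C=C/C(=O)C1C(=O)C(C)C(=O)C(C)C1=O | intermediate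
11 | (2E)-1-(2,4,6-trihydroxy-3,5-dimethylphenyl)icos-2-en-1-one | CCCCCCCCCCCCCCCCC/C=C/C(=O)c1c(O)c(C)c(O)c(C)c1O | intermediate
12 | (2S)-2-heptadecyl-5,7-dihydroxy-6,8-dimethyl-2,3-dihydro-4H-chromen-4-one | CCCCCCCCCCCCCCCCC[C@H]1CC(=O)c2c(O)c(C)c(O)c(C)c2O1 | target

**Step count**

Total steps: 5. Longest linear sequence: 4 steps (4 → 7 → 9 → 11 → 12; the branch 1 → 3 joins at step 3).

**Three steps most likely to fail, with fallbacks**

Step 3 (trianion acylation). The risks are γ-deprotonation of 3, conjugate addition, and low reactivity of the aggregated trianion. The fallback masks two of the three acidic sites in a pyrone. It sets out from 7: DBU in refluxing toluene lactonises it to 4-hydroxy-3,5,6-trimethyl-2H-pyran-2-one F1. Double deprotonation of this pyrone (OH and 6-methyl; LiN(iPr)2, 2.2 equiv, THF, −78 °C) gives a softer, less basic carbon nucleophile, which is acylated by 3 to give 4-hydroxy-3,5-dimethyl-6-[(3E)-2-oxohenicos-3-en-1-yl]-2H-pyran-2-one F2. Mg(OMe)2 in MeOH then opens the lactone by methanolysis, so the fallback comes back to the route at 9, formed in the flask under the conditions of step 4.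

Step 4 (Claisen closure with the enone present). The risks are methoxide addition to the enone, premature racemic ring closure, and diversion to the lactone. The fallback forms ring A on a chain without the enone and brings in the C17 chain and the stereocentre afterwards through a chromone. It sets out from 7: its trianion 8 is acetylated with 5 to give methyl 2,4-dimethyl-3,5,7-trioxooctanoate F3. Mg(OMe)2/MeOH closes this to 1-(2,4,6-trihydroxy-3,5-dimethylphenyl)ethan-1-one F4. Fourfold deprotonation with LiN(SiMe3)2 (4.2 equiv, THF, −78 °C) and C-acylation with stearoyl chloride give 1-(2,4,6-trihydroxy-3,5-dimethylphenyl)icosane-1,3-dione F5. H2SO4 in AcOH cyclodehydrates it to 2-heptadecyl-5,7-dihydroxy-6,8-dimethyl-4H-chromen-4-one F6. Asymmetric copper hydride 1,4-reduction then sets C2 (Cu(OAc)2, DTBM-SEGPHOS with the ligand enantiomer fixed in a test run, excess (EtO)2MeSiH, t-BuOH, PhMe; NH4F work-up to free the phenols), and the fallback comes back to the route at 12.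

Step 5 (catalyst-controlled oxa-Michael). The risks are low ee from background closure, the wrong sense of induction, and erosion by retro-oxa-Michael. The fallback resolves instead of inducing. It sets out from 11: catalytic Et3N in CH2Cl2 closes it to rac-2-heptadecyl-5,7-dihydroxy-6,8-dimethyl-2,3-dihydro-4H-chromen-4-one F7. Kinetic resolution by asymmetric transfer hydrogenation (Cp*RhCl[TsDPEN], HCO2H/Et3N, using the catalyst enantiomer that reduces the (R)-ketone) converts the unwanted enantiomer into the cis alcohol (2R,4S)-2-heptadecyl-6,8-dimethyl-3,4-dihydro-2H-chromene-4,5,7-triol F8. This is removed by chromatography, and the unreacted (S)-ketone is where the fallback comes back to the route, at 12 (at most 50 % yield).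

**Further compounds**

F1 | step 3 | 4-hydroxy-3,5,6-trimethyl-2H-pyran-2-one | CC1=C(C)C(O)=C(C)C(=O)O1
F2 | step 3 | 4-hydroxy-3,5-dimethyl-6-[(3E)-2-oxohenicos-3-en-1-yl]-2H-pyran-2-one | CCCCCCCCCCCCCCCCC/C=C/C(=O)CC1=C(C)C(O)=C(C)C(=O)O1
F3 | step 4 | methyl 2,4-dimethyl-3,5,7-trioxooctanoate | CC(=O)CC(=O)C(C)C(=O)C(C)C(=O)OC
F4 | step 4 | 1-(2,4,6-trihydroxy-3,5-dimethylphenyl)ethan-1-one | CC(=O)c1c(O)c(C)c(O)c(C)c1O
F5 | step 4 | 1-(2,4,6-trihydroxy-3,5-dimethylphenyl)icosane-1,3-dione | CCCCCCCCCCCCCCCCCC(=O)CC(=O)c1c(O)c(C)c(O)c(C)c1O
F6 | step 4 | 2-heptadecyl-5,7-dihydroxy-6,8-dimethyl-4H-chromen-4-one | CCCCCCCCCCCCCCCCCC1=CC(=O)c2c(O)c(C)c(O)c(C)c2O1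
F7 | step 5 | rac-2-heptadecyl-5,7-dihydroxy-6,8-dimethyl-2,3-dihydro-4H-chromen-4-one | CCCCCCCCCCCCCCCCCC1CC(=O)c2c(O)c(C)c(O)c(C)c2O1
F8 | step 5 | (2R,4S)-2-heptadecyl-6,8-dimethyl-3,4-dihydro-2H-chromene-4,5,7-triol | CCCCCCCCCCCCCCCCC[C@@H]1C[C@H](O)c2c(O)c(C)c(O)c(C)c2O1
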